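**Strategy.** Ring B of the clerodane is closed by a [4+2] annulation across the bare C-6–C-7 ethano bridge that links the quaternary C-5 to C-8. Vinyltriphenylphosphonium bromide supplies C-6–C-7: the regiodefined enolate of the C-4 ketone adds at C-5 (Michael, C-5–C-6) and the resulting ylide olefinates the C-8 acetyl group (intramolecular Wittig, C-7=C-8). This sets C-5 anti to the C-10 substituent and leaves no activating group behind. The precursor is a monocyclic silyl enol ether whose C-10 carries a quaternary C-9 (methyl, acetyl, benzyl ester). C-10 is set by catalysis; C-5, C-8 (hydrogenation) and C-9 (decarboxylative radical addition, chain equatorial) follow by substrate control.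

Key step: step 4

Remark: clerodane atom numbers (C-1 to C-20) are used for all intermediates, written "C-n" to keep them apart from compound numbers. Compounds 5, 7 and 9–13 are mixtures of epimers at C-9; this centre is erased in step 6, so it carries no descriptor in their SMILES.
Assumption: in step 2 whichever enantiomer of the oxazaborolidinium salt delivers the (1R) adduct is used.

**Step 1**
Reactants: 1 benzyl propanoate
Product: 3 1-(benzyloxy)-1-(tert-butyldimethylsilyloxy)prop-1-ene (E/Z mixture), via lithium enolate 2 (not isolated)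
Conditions: LiN(iPr)2, THF, −78 °C; TBSCl, HMPA, −78 °C to rt
Reagents that add atoms: tert-butyldimethylsilyl chloride, CC(C)(C)[Si](C)(C)Cl
Why: Kinetic ester deprotonation and O-silylation of the lithium enolate (silyl ketene acetal formation); the alkene geometry is irrelevant because the α-carbon stereocentre is erased in step 3.

**Step 2**
Reactants: 3 silyl ketene acetal; 4 2-methylcyclohex-2-en-1-one
Product: 5 benzyl 2-[(1R)-3-(tert-butyldimethylsilyloxy)-2-methylcyclohex-2-en-1-yl]propanoate (C-9 epimers)
Conditions: N-protonated oxazaborolidine from the appropriate α,α-diphenylprolinol enantiomer and 2-methylphenylboronic acid, N(SO2CF3)2 salt (20 mol %), toluene, −40 °C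
Reagents that add atoms: none
Why: Chiral Lewis acid-catalysed Mukaiyama–Michael addition, in which the boron cation binds the enone carbonyl and shields one face of the β-carbon so that the ketene acetal sets C-10, while silyl transfer delivers the regiodefined C-4=C-5 silyl enol ether directly.

**Step 3**
Reactants: 5 Michael adduct
Product: 7 benzyl 2-[(1S)-3-(tert-butyldimethylsilyloxy)-2-methylcyclohex-2-en-1-yl]-2-methyl-3-oxobutanoate (C-9 epimers; same spatial arrangement at C-10 as in 5), via lithium ester enolate 6 (not isolated)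
Conditions: LiN(iPr)2, THF, −78 °C; CH3COCl, −78 °C
Reagents that add atoms: acetyl chloride, CC(=O)Cl
Why: Claisen-type C-acylation of the fully substituted lithium ester enolate installs the C-8/C-17 acetyl group while the ring ketone stays masked as its silyl enol ether; C-9 becomes quaternary with a configuration that does not matter.

**Step 4**
Reactants: 7 β-keto ester silyl enol ether; 8 vinyltriphenylphosphonium bromide
Product: 11 benzyl (4aR,8aS)-1,2,4a-trimethyl-5-oxo-1,4,4a,5,6,7,8,8a-octahydronaphthalene-1-carboxylate (trans-fused; C-4 ketone; C-7=C-8; C-9 epimers), via ammonium enolate 9 (not isolated), via phosphonium ylide 10 (not isolated)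
Conditions: 8 (1.5 equiv), Bu4N[Ph3SiF2] added slowly, THF/MeCN, −20 °C to 60 °C
Reagents that add atoms: none
Why: Fluoride cleaves the silyl enol ether to the regiodefined tetrasubstituted enolate 9, which adds through C-5 to the vinylphosphonium salt (Michael addition, C-5–C-6 bond) to give ylide 10, and 10 olefinates the C-8 ketone intramolecularly (Wittig, C-7=C-8) with loss of Ph3PO. The closest known reaction type is the Schweizer annulation, in which an enolate with a carbonyl group in 1,5-relationship and vinyltriphenylphosphonium bromide give a cyclohexene by Michael addition and intramolecular Wittig olefination. Ring B is the only ring closed, by six-membered intramolecular carbonyl olefination (attack of ylide carbon C-7 on the exocyclic C-8 carbonyl, then oxaphosphetane collapse), so that overall the C-5–C-10–C-9–C-8 unit and a two-carbon unit combine in a [4+2] annulation. The new stereocentre C-5 is controlled by C-10: the electrophile attacks the enolate face anti to the bulky C-10 substituent, which places C-6 trans to C-9 and so gives the trans ring fusion with the C-19 methyl anti to H-10. The step needs C- over O-alkylation and no proton transfer from C-3 or the acetyl methyl to the enolate, which is secured by liberating 9 slowly in the presence of excess 8 (the bridged aldol that such a transfer could cause is reversible and cannot dehydrate). It also needs the ylide to choose the C-8 ketone, which it should because the benzyl ester is far less electrophilic and the C-4 ketone could be reached only through a four-membered ring.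

**Step 5**
Reactants: 11 octalone benzyl ester
Product: 13 (2R,4aR,8aS)-1,2,4a-trimethyl-5-oxodecahydronaphthalene-1-carboxylic acid (trans-fused; C-17 methyl equatorial; C-9 epimers), via unsaturated keto acid 12 (not isolated)
Conditions: H2 (4 atm), Pd/C, EtOAc, rt
Reagents that add atoms: none
Why: Heterogeneous hydrogenation cleaves the benzyl ester by hydrogenolysis and saturates C-7=C-8 from the β-face, opposite the axial C-19 methyl and the pseudo-axial C-9 substituent, so that H-8 is β and the C-17 methyl equatorial in both C-9 epimers.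

**Step 6**
Reactants: 13 keto acid; 14 vinylboronic acid pinacol ester
Product: 15 (4aR,5S,6R,8aR)-5,6,8a-trimethyl-5-[2-(4,4,5,5-tetramethyl-1,3,2-dioxaborolan-2-yl)ethyl]octahydronaphthalen-1(2H)-one (clerodane 5R,8R,9S,10R)
Conditions: 14 (3 equiv), Ir[dF(CF3)ppy]2(dtbbpy)PF6 (2 mol %), Cs2CO3 (0.5 equiv), DMF, blue LEDs, rt
Reagents that add atoms: none
Why: Photoredox decarboxylative Giese addition, in which the planar tertiary C-9 radical common to both epimers adds to the vinyl boronate on the β-face (equatorial attack, anti to the axial C-19 methyl) before reduction and protonation of the α-boryl radical, which sets C-9 with axial methyl and equatorial two-carbon chain.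

**Step 7**
Reactants: 15 keto boronate
Product: 17 (4aR,5S,6R,8aR)-5,6,8a-trimethyl-5-[2-(4,4,5,5-tetramethyl-1,3,2-dioxaborolan-2-yl)ethyl]-3,4,4a,5,6,7,8,8a-octahydronaphthalen-1-yl trifluoromethanesulfonate, via potassium enolate 16 (not isolated)
Conditions: KN(SiMe3)2, THF, −78 °C; PhNTf2; NH4Cl aq.
Reagents that add atoms: N-phenylbis(trifluoromethanesulfonimide), FC(F)(F)S(=O)(=O)N(c1ccccc1)S(=O)(=O)C(F)(F)F
Why: The C-4 ketone can enolise only toward C-3 because C-5 is quaternary, so O-triflation of the potassium enolate gives a single enol triflate, and the alkyl pinacol boronate tolerates the hindered amide base at low temperature.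

**Step 8**
Reactants: 17 enol triflate
Product: 18 2-{2-[(1S,2R,4aR,8aR)-1,2,4a,5-tetramethyl-1,2,3,4,4a,7,8,8a-octahydronaphthalen-1-yl]ethyl}-4,4,5,5-tetramethyl-1,3,2-dioxaborolane (clerodane 5R,8R,9S,10R; C-3=C-4)
Conditions: MeZnCl, Pd(PPh3)4 (5 mol %), THF, 50 °C
Reagents that add atoms: methylzinc chloride, C[Zn]Cl
Why: Negishi cross-coupling of the enol triflate with methylzinc chloride installs C-18 and fixes the C-3=C-4 alkene, while the alkyl boronate does not transmetalate in the absence of base.

**Step 9**
Reactants: 19 4-(tert-butyldimethylsilyloxy)but-2-yn-1-ol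
Product: 21 (Z)-4-(tert-butyldimethylsilyloxy)-3-iodobut-2-en-1-ol, via alkenylalanate 20 (not isolated)
Conditions: NaAlH2(OCH2CH2OCH3)2, THF, 0 °C; I2, −78 °C to 0 °C
Reagents that add atoms: iodine, II
Why: Hydroxyl-directed trans-hydroalumination of the propargylic alcohol places aluminium on the distal alkyne carbon in a five-membered alanate, and iodinolysis with retention gives the (Z)-iodoalkene with iodine cis to the free CH2OH.

**Step 10**
Reactants: 21 iodo alcohol; 22 docosanoyl chloride
Product: 23 (Z)-4-(tert-butyldimethylsilyloxy)-3-iodobut-2-en-1-yl docosanoate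
Conditions: Et3N, DMAP (cat.), CH2Cl2, 0 °C to rt
Reagents that add atoms: none
Why: DMAP-catalysed acylation of the only free (primary allylic) hydroxyl, the other oxygen being silylated, so that the ester sits on the future O-15.

**Step 11**
Reactants: 18 alkyl boronate; 23 alkenyl iodide
Product: 24 (13E)-16-(tert-butyldimethylsilyloxy)cleroda-3,13-dien-15-yl docosanoate (5R,8R,9S,10R)
Conditions: Pd(dppf)Cl2 (10 mol %), AsPh3, Cs2CO3, DMF/H2O, 50 °C
Reagents that add atoms: none
Why: B-alkyl Suzuki–Miyaura coupling joins C-12 to C-13 with retention of alkene geometry (C-12 cis to C-15, hence 13E), oxidative addition into the C–I bond being much faster than ionisation of the allylic ester.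

**Step 12**
Reactants: 24 silyl ether
Product: 25 (13E)-16-hydroxycleroda-3,13-dien-15-yl docosanoate (5R,8R,9S,10R), the target
Conditions: HF·pyridine, pyridine/THF, 0 °C to rt
Reagents that add atoms: none
Why: Fluoride cleavage of the primary silyl ether under non-basic conditions leaves the ester untouched, and acyl migration cannot occur because the two oxygenated carbons are trans on the alkene.

**Compound list**
1 | benzyl propanoate | CCC(=O)OCc1ccccc1 | starting material
2 | lithium enolate of benzyl propanoate | CC=C([O-])OCc1ccccc1.[Li+] | intermediate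
3 | 1-(benzyloxy)-1-(tert-butyldimethylsilyloxy)prop-1-ene | CC=C(OCc1ccccc1)O[Si](C)(C)C(C)(C)C | intermediate
4 | 2-methylcyclohex-2-en-1-one | CC1=CCCCC1=O | starting material
5 | benzyl 2-[(1R)-3-(tert-butyldimethylsilyloxy)-2-methylcyclohex-2-en-1-yl]propanoate | CC(C(=O)OCc1ccccc1)[C@H]2CCCC(O[Si](C)(C)C(C)(C)C)=C2C | intermediate
6 | lithium ester enolate of 5 | CC(=C([O-])OCc1ccccc1)[C@H]2CCCC(O[Si](C)(C)C(C)(C)C)=C2C.[Li+] | intermediate
7 | benzyl 2-[(1S)-3-(tert-butyldimethylsilyloxy)-2-methylcyclohex-2-en-1-yl]-2-methyl-3-oxobutanoate | CC(=O)C(C)(C(=O)OCc1ccccc1)[C@H]2CCCC(O[Si](C)(C)C(C)(C)C)=C2C | intermediate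
8 | vinyltriphenylphosphonium bromide | C=C[P+](c1ccccc1)(c1ccccc1)c1ccccc1.[Br-] | starting material
9 | tetrabutylammonium enolate (C-4/C-5) of desilylated 7 | CC(=O)C(C)(C(=O)OCc1ccccc1)[C@H]2CCCC([O-])=C2C.CCCC[N+](CCCC)(CCCC)CCCC | intermediate
10 | phosphonium ylide: ring ketone with C-5 bearing methyl and CH2CH=PPh3 trans to the C-10 side chain | CC(=O)C(C)(C(=O)OCc1ccccc1)[C@H]2CCCC(=O)[C@]2(C)CC=P(c3ccccc3)(c4ccccc4)c5ccccc5 | intermediate
11 | benzyl (4aR,8aS)-1,2,4a-trimethyl-5-oxo-1,4,4a,5,6,7,8,8a-octahydronaphthalene-1-carboxylate | O=C(OCc1ccccc1)C2(C)C(C)=CC[C@@]3(C)C(=O)CCC[C@H]23 | intermediate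
12 | (4aR,8aS)-1,2,4a-trimethyl-5-oxo-1,4,4a,5,6,7,8,8a-octahydronaphthalene-1-carboxylic acid | OC(=O)C1(C)C(C)=CC[C@@]2(C)C(=O)CCC[C@H]12 | intermediate
13 | (2R,4aR,8aS)-1,2,4a-trimethyl-5-oxodecahydronaphthalene-1-carboxylic acid | OC(=O)C1(C)[C@H](C)CC[C@@]2(C)C(=O)CCC[C@H]12 | intermediate
14 | vinylboronic acid pinacol ester | C=CB1OC(C)(C)C(C)(C)O1 | starting material
15 | (4aR,5S,6R,8aR)-5,6,8a-trimethyl-5-[2-(pinacolboryl)ethyl]octahydronaphthalen-1(2H)-one | CC1(C)OB(CC[C@@]2(C)[C@H](C)CC[C@@]3(C)C(=O)CCC[C@H]23)OC1(C)C | intermediate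
16 | potassium enolate of 15 | CC1(C)OB(CC[C@@]2(C)[C@H](C)CC[C@@]3(C)C([O-])=CCC[C@H]23)OC1(C)C.[K+] | intermediate
17 | enol triflate of 15 (C-3=C-4, OTf on C-4) | CC1(C)OB(CC[C@@]2(C)[C@H](C)CC[C@@]3(C)C(OS(=O)(=O)C(F)(F)F)=CCC[C@H]23)OC1(C)C | intermediate
18 | 2-{2-[(1S,2R,4aR,8aR)-1,2,4a,5-tetramethyl-1,2,3,4,4a,7,8,8a-octahydronaphthalen-1-yl]ethyl}-4,4,5,5-tetramethyl-1,3,2-dioxaborolane | CC1(C)OB(CC[C@@]2(C)[C@H](C)CC[C@@]3(C)C(C)=CCC[C@H]23)OC1(C)C | intermediate
19 | 4-(tert-butyldimethylsilyloxy)but-2-yn-1-ol | OCC#CCO[Si](C)(C)C(C)(C)C | starting material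
20 | sodium alkenylalanate (five-membered oxaluminole ate complex) | COCCO[Al-]1(OCCOC)OCC=C1CO[Si](C)(C)C(C)(C)C.[Na+] | intermediate
21 | (Z)-4-(tert-butyldimethylsilyloxy)-3-iodobut-2-en-1-ol | OC/C=C(/CO[Si](C)(C)C(C)(C)C)I | intermediate
22 | docosanoyl chloride | CCCCCCCCCCCCCCCCCCCCCC(=O)Cl | starting material
23 | (Z)-4-(tert-butyldimethylsilyloxy)-3-iodobut-2-en-1-yl docosanoate | CCCCCCCCCCCCCCCCCCCCCC(=O)OC/C=C(/CO[Si](C)(C)C(C)(C)C)I | intermediate
24 | (13E)-16-(tert-butyldimethylsilyloxy)cleroda-3,13-dien-15-yl docosanoate | CCCCCCCCCCCCCCCCCCCCCC(=O)OC/C=C(/CO[Si](C)(C)C(C)(C)C)CC[C@@]1(C)[C@H](C)CC[C@@]2(C)C(C)=CCC[C@H]12 | intermediate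
25 | (13E)-16-hydroxycleroda-3,13-dien-15-yl docosanoate | CCCCCCCCCCCCCCCCCCCCCC(=O)OC/C=C(/CO)CC[C@@]1(C)[C@H](C)CC[C@@]2(C)C(C)=CCC[C@H]12 | target

**Count.** Total: 12 steps. Longest linear sequence: 10 steps (1–8, 11, 12); steps 9–10 make the side-chain fragment.

**Steps most likely to fail**

1. Step 4. The free enolate may take a proton from the acetyl methyl or C-3 before it meets the phosphonium salt (loss of regiocontrol), or the sequence may stall after the Michael addition because the ylide does not engage the hindered ketone. The fallback sets out from 7 and replaces the Wittig closure by a Michael–aldol closure. Fluoride (Bu4N[Ph3SiF2]) and diphenyl(vinyl)phosphine oxide should give, again in one operation forming C-5–C-6 and C-7–C-8, the bicyclic β-hydroxy phosphine oxide F1. Horner–Wittig elimination (NaH, DMF, 50 °C) then comes back to the route at 11.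

2. Step 2. Facial discrimination on the α-methyl enone may be poor, or achiral silyl-cation catalysis may compete, so that C-10 is formed with low enantiomeric purity. The fallback sets out from 4 and moves the asymmetric event to a ketone reduction with chirality transfer.
   - CBS reduction with (S)-2-methyl-CBS-oxazaborolidine and BH3·SMe2 should give (R)-2-methylcyclohex-2-en-1-ol F2.
   - Propanoyl chloride/pyridine gives the propanoate F3.
   - Ireland–Claisen rearrangement (LiN(iPr)2, TBSCl, THF, −78 °C to rt, then aqueous acid) transfers the carbinol configuration suprafacially to C-10 and gives 2-[(1R)-2-methylcyclohex-2-en-1-yl]propanoic acid F4.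
   - Benzyl bromide/K2CO3 gives the benzyl ester F5.
   - Hydroboration–oxidation (BH3·THF; NaOH, H2O2) gives the C-4 alcohol F6, and Dess–Martin periodinane the ketone F7.
   - Equilibrating silylation (TBSOTf, Et3N, CH2Cl2) toward the more substituted enol ether comes back to the route at 5.

3. Step 6. Capture of the hindered tertiary radical by the vinyl boronate may be slower than radical disproportionation or back electron transfer, so that decarboxylation gives alkenes or the reduced hydrocarbon. The fallback sets out from 13 and switches from oxidative to reductive radical generation. N-hydroxyphthalimide with N,N'-diisopropylcarbodiimide and DMAP gives the redox-active ester F8. Its reductive Giese coupling with 14 (Ru(bpy)3(PF6)2, Hantzsch ester, iPr2NEt, blue light) comes back to the route at 15.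

**Further compounds**
F1 | step 4 | benzyl (4aR,8aS)-3-(diphenylphosphoryl)-2-hydroxy-1,2,4a-trimethyl-5-oxodecahydronaphthalene-1-carboxylate | O=C(OCc1ccccc1)C2(C)C(C)(O)C(P(=O)(c4ccccc4)c5ccccc5)C[C@@]3(C)C(=O)CCC[C@H]23
F2 | step 2 | (R)-2-methylcyclohex-2-en-1-ol | O[C@@H]1CCCC=C1C
F3 | step 2 | (R)-2-methylcyclohex-2-en-1-yl propanoate | CCC(=O)O[C@@H]1CCCC=C1C
F4 | step 2 | 2-[(1R)-2-methylcyclohex-2-en-1-yl]propanoic acid | CC(C(=O)O)[C@H]1CCCC=C1C
F5 | step 2 | benzyl 2-[(1R)-2-methylcyclohex-2-en-1-yl]propanoate | CC(C(=O)OCc1ccccc1)[C@H]2CCCC=C2C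
F6 | step 2 | benzyl 2-[(1S)-3-hydroxy-2-methylcyclohexyl]propanoate | CC(C(=O)OCc1ccccc1)[C@H]2CCCC(O)C2C
F7 | step 2 | benzyl 2-[(1S)-2-methyl-3-oxocyclohexyl]propanoate | CC(C(=O)OCc1ccccc1)[C@H]2CCCC(=O)C2C
F8 | step 6 | 1,3-dioxoisoindolin-2-yl (2R,4aR,8aS)-1,2,4a-trimethyl-5-oxodecahydronaphthalene-1-carboxylate | O=C(ON1C(=O)c2ccccc2C1=O)C3(C)[C@H](C)CC[C@@]4(C)C(=O)CCC[C@H]34
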